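The flavone is disconnected across ring C at C3–C4 and O1–C2. The C4 carbonyl, the C3 methine and the aryl-bearing C2 make up a 1,3-dioxygenated three-carbon unit, which a 3,5-diarylisoxazole stores as a latent 1,3-diketone. A single nitrile oxide–alkyne cycloaddition joins the ring A dipole carbon (future C4) to the terminal carbon of a ring B arylacetylene (future C3) and sets the oxidation level of C2 and C4 without enolate chemistry. The dipole precursor is an ortho-benzyloxy trimethoxybenzaldoxime, the partner a benzyloxy-dimethoxyphenylacetylene. One hydrogenolysis then opens the N–O bond and frees both phenols, and aqueous acid closes ring C.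

Key step: step 6

Remark: 2,3,4-trimethoxyphenol (1) is taken as a purchasable compound; the target has no stereocentre, and the double-bond geometries drawn for 4, 10 and 13 are the ones normally obtained and have no bearing on the outcome.

Step 1
Reactants: 1 2,3,4-trimethoxyphenol
Product: 2 2-hydroxy-3,4,5-trimethoxybenzaldehyde
Conditions: MgCl2, Et3N, (CH2O)n, MeCN, reflux; then 1 M HCl
Reagents that add atoms: paraformaldehyde (formaldehyde), C=O
Why: Casnati–Skattebøl ortho-formylation, in which the magnesium phenoxide delivers formaldehyde through a chelated six-membered transition state to the only free ortho position of 1 and a second formaldehyde oxidizes the benzylic alkoxide by hydride transfer, so the para-blocked phenol should give the salicylaldehyde regiospecifically.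

Step 2
Reactants: 2 2-hydroxy-3,4,5-trimethoxybenzaldehyde
Product: 3 2-benzyloxy-3,4,5-trimethoxybenzaldehyde
Conditions: BnBr, K2CO3, DMF, 60 °C
Reagents that add atoms: benzyl bromide, BrCc1ccccc1
Why: Williamson etherification of the phenoxide with a reactive benzylic bromide, where DMF and gentle heating should overcome the hydrogen bond to the ortho formyl group and the flanking methoxy group.

Step 3
Reactants: 3 2-benzyloxy-3,4,5-trimethoxybenzaldehyde
Product: 4 (E)-2-benzyloxy-3,4,5-trimethoxybenzaldehyde oxime
Conditions: NH2OH·HCl, NaOAc, EtOH/H2O, rt to 50 °C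
Reagents that add atoms: hydroxylamine hydrochloride, Cl.NO
Why: Oxime formation by acetate-buffered condensation of the aldehyde with hydroxylamine is fast, leaves the benzyl and methyl ethers untouched and should give the thermodynamically favoured E aldoxime.

Step 4
Reactants: 5 3-hydroxy-4,5-dimethoxybenzaldehyde
Product: 6 3-benzyloxy-4,5-dimethoxybenzaldehyde
Conditions: BnBr, K2CO3, DMF, rt to 50 °C
Reagents that add atoms: benzyl bromide, BrCc1ccccc1
Why: Williamson etherification masks the ring B phenol, which would otherwise be deprotonated in steps 5 and 6 and could add to the nitrile oxide, and the benzyl group is later removed in the same hydrogenolysis that opens the isoxazole.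

Step 5
Reactants: 6 3-benzyloxy-4,5-dimethoxybenzaldehyde; 7 dimethyl (1-diazo-2-oxopropyl)phosphonate
Product: 9 1-benzyloxy-5-ethynyl-2,3-dimethoxybenzene, via diazoalkene 8 (not isolated)
Conditions: K2CO3, MeOH, 0 °C to rt
Reagents that add atoms: dimethyl (1-diazo-2-oxopropyl)phosphonate (compound 7), COP(=O)(OC)C(=[N+]=[N-])C(C)=O
Why: Seyferth–Gilbert homologation in its Ohira–Bestmann form, in which methanolysis of 7 releases the diazomethylphosphonate anion, this olefinates the non-enolisable aldehyde in Horner–Wadsworth–Emmons fashion to diazoalkene 8, and loss of N2 followed by a 1,2-hydride shift should give the terminal alkyne.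

Step 6
Reactants: 4 (E)-2-benzyloxy-3,4,5-trimethoxybenzaldehyde oxime; 9 1-benzyloxy-5-ethynyl-2,3-dimethoxybenzene
Product: 12 3-(2-benzyloxy-3,4,5-trimethoxyphenyl)-5-(3-benzyloxy-4,5-dimethoxyphenyl)isoxazole, via hydroximoyl chloride 10 (not isolated), via nitrile oxide 11 (not isolated)
Conditions: 4 (1.3 equiv), NCS, DMF, 25–40 °C; then 9 (1.0 equiv), Et3N by syringe pump over several hours, 0 °C to rt
Reagents that add atoms: none
Why: NCS chlorinates the aldoxime carbon to hydroximoyl chloride 10, and slow addition of Et3N eliminates HCl so that nitrile oxide 11 is released a little at a time in the presence of alkyne 9. The dipole then adds across the triple bond in a concerted, asynchronous [3+2] process, its carbon bonding to the terminal alkyne carbon (C3–C4 of the target) and its oxygen to the aryl-bearing carbon (future C2); this is a Huisgen 1,3-dipolar cycloaddition of an aryl nitrile oxide to a terminal arylacetylene, a standard entry to 3,5-diarylisoxazoles. The isoxazole ring is closed by intermolecular cycloaddition, both ring bonds forming in the same event, so the aromatic heterocycle should arise directly without a separate cyclization or oxidation. No stereocentre is created. The step needs regioselectivity for the 3,5- over the 3,4-diaryl isomer, which the unsubstituted alkyne terminus secures on steric and frontier-orbital grounds, and it needs cycloaddition to outrun dimerization of 11 to the furoxan, which the slow release of the dipole, the hindering ortho-benzyloxy group and the absence of free phenols should secure.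

Step 7
Reactants: 12 3-(2-benzyloxy-3,4,5-trimethoxyphenyl)-5-(3-benzyloxy-4,5-dimethoxyphenyl)isoxazole
Product: 13 (Z)-3-amino-3-(2-hydroxy-3,4,5-trimethoxyphenyl)-1-(3-hydroxy-4,5-dimethoxyphenyl)prop-2-en-1-one
Conditions: H2 (1 atm), 10% Pd/C, EtOAc/EtOH, rt
Reagents that add atoms: none
Why: Catalytic hydrogenolysis over palladium cleaves the two benzylic C–O bonds and the weak isoxazole N–O bond in one operation (reductive isoxazole opening to a β-enaminoketone), and the product is a hydrogen-bonded vinylogous amide that should resist further reduction at one atmosphere.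

Step 8
Reactants: 13 (Z)-3-amino-3-(2-hydroxy-3,4,5-trimethoxyphenyl)-1-(3-hydroxy-4,5-dimethoxyphenyl)prop-2-en-1-one
Product: 15 2-(3-hydroxy-4,5-dimethoxyphenyl)-6,7,8-trimethoxy-4H-chromen-4-one, via beta-diketone 14 (not isolated)
Conditions: 2 M HCl, EtOH, reflux
Reagents that add atoms: water, O
Why: Acid hydrolysis of the vinylogous amide gives β-diketone 14, whose ortho phenol adds to the ring B carbonyl and loses water to form the γ-pyrone, the cyclodehydration that closes a Baker–Venkataraman flavone synthesis, under conditions too mild to cleave aryl methyl ethers.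

Compound list
1 | 2,3,4-trimethoxyphenol | COc1ccc(O)c(OC)c1OC | starting material
2 | 2-hydroxy-3,4,5-trimethoxybenzaldehyde | COc1cc(C=O)c(O)c(OC)c1OC | intermediate
3 | 2-benzyloxy-3,4,5-trimethoxybenzaldehyde | COc1cc(C=O)c(OCc2ccccc2)c(OC)c1OC | intermediate
4 | (E)-2-benzyloxy-3,4,5-trimethoxybenzaldehyde oxime | COc1cc(/C=N/O)c(OCc2ccccc2)c(OC)c1OC | intermediate
5 | 3-hydroxy-4,5-dimethoxybenzaldehyde | COc1cc(C=O)cc(O)c1OC | starting material
6 | 3-benzyloxy-4,5-dimethoxybenzaldehyde | COc1cc(C=O)cc(OCc2ccccc2)c1OC | intermediate
7 | dimethyl (1-diazo-2-oxopropyl)phosphonate | COP(=O)(OC)C(=[N+]=[N-])C(C)=O | starting material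
8 | 1-benzyloxy-5-(2-diazoethenyl)-2,3-dimethoxybenzene | COc1cc(C=C=[N+]=[N-])cc(OCc2ccccc2)c1OC | intermediate (not isolated)
9 | 1-benzyloxy-5-ethynyl-2,3-dimethoxybenzene | C#Cc1cc(OC)c(OC)c(OCc2ccccc2)c1 | intermediate
10 | (Z)-2-benzyloxy-N-hydroxy-3,4,5-trimethoxybenzimidoyl chloride | COc1cc(/C(Cl)=N/O)c(OCc2ccccc2)c(OC)c1OC | intermediate (not isolated)
11 | 2-benzyloxy-3,4,5-trimethoxybenzonitrile oxide | COc1cc(C#[N+][O-])c(OCc2ccccc2)c(OC)c1OC | intermediate (not isolated)
12 | 3-(2-benzyloxy-3,4,5-trimethoxyphenyl)-5-(3-benzyloxy-4,5-dimethoxyphenyl)isoxazole | COc1cc(-c2cc(-c3cc(OC)c(OC)c(OCc4ccccc4)c3)on2)c(OCc2ccccc2)c(OC)c1OC | intermediate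
13 | (Z)-3-amino-3-(2-hydroxy-3,4,5-trimethoxyphenyl)-1-(3-hydroxy-4,5-dimethoxyphenyl)prop-2-en-1-one | COc1cc(/C(N)=C/C(=O)c2cc(O)c(OC)c(OC)c2)c(O)c(OC)c1OC | intermediate
14 | 1-(2-hydroxy-3,4,5-trimethoxyphenyl)-3-(3-hydroxy-4,5-dimethoxyphenyl)propane-1,3-dione | COc1cc(C(=O)CC(=O)c2cc(O)c(OC)c(OC)c2)c(O)c(OC)c1OC | intermediate (not isolated)
15 | 2-(3-hydroxy-4,5-dimethoxyphenyl)-6,7,8-trimethoxy-4H-chromen-4-one (3'-hydroxy-4',5',6,7,8-pentamethoxyflavone) | COc1cc(-c2cc(=O)c3cc(OC)c(OC)c(OC)c3o2)cc(O)c1OC | target

Total step count: 8. Longest linear sequence: 6 steps (steps 1, 2, 3, 6, 7, 8); the ring B branch (steps 4, 5) joins at step 6.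

Steps most likely to fail

Step 6. Dimerization of the nitrile oxide may outpace its addition to the alkyne, and electrophilic chlorination of the electron-rich ring may compete with chlorination at the oxime carbon. The fallback builds the same isoxazole stepwise without a nitrile oxide, setting out from aldehyde 3 and alkyne 9. Deprotonation of 9 with n-BuLi (THF, −78 °C) and addition to 3 should give the racemic propargylic alcohol 1-(2-benzyloxy-3,4,5-trimethoxyphenyl)-3-(3-benzyloxy-4,5-dimethoxyphenyl)prop-2-yn-1-ol F1. Oxidation with MnO2 (CH2Cl2, rt) should give the ynone 1-(2-benzyloxy-3,4,5-trimethoxyphenyl)-3-(3-benzyloxy-4,5-dimethoxyphenyl)prop-2-yn-1-one F2. Condensation with NH2OH·HCl in pyridine/EtOH at the carbonyl should give the ynone oxime F3, whose geometric isomers equilibrate so that the hydroxyl can reach the alkyne. AuCl3-catalysed 5-endo-dig O-cyclization of the oxime onto the triple bond (CH2Cl2, rt) should then deliver isoxazole 12, where the route is rejoined. Nitrogen ends on the carbon bearing ring A by construction, so the regiochemistry does not depend on a cycloaddition.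

Step 7. Cleavage of the N–O bond may lag behind debenzylation and stall on the catalyst, or the enaminone may be reduced further on prolonged exposure. The fallback separates the two events and uses no hydrogen, setting out from 12. BCl3 with pentamethylbenzene as cation scavenger (CH2Cl2, −78 °C) should remove both benzyl ethers while leaving the methyl ethers, giving 3-(2-hydroxy-3,4,5-trimethoxyphenyl)-5-(3-hydroxy-4,5-dimethoxyphenyl)isoxazole F4. Reductive N–O cleavage with Mo(CO)6 and water in MeCN at reflux should then give enaminoketone 13, where the route is rejoined.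

Step 1. Formylation of the hindered, electron-rich magnesium phenoxide may stop at low conversion or divert into hydroxymethyl and methoxymethyl by-products. The fallback replaces electrophilic formylation by directed ortho-metalation, setting out from 1. MOMCl and i-Pr2NEt (CH2Cl2, 0 °C to rt) should give the ether 1,2,3-trimethoxy-4-(methoxymethoxy)benzene F5. Lithiation with n-BuLi/TMEDA (THF, −78 to 0 °C), directed to the position ortho to the chelating OMOM group, and a DMF quench should give 3,4,5-trimethoxy-2-(methoxymethoxy)benzaldehyde F6. HCl in MeOH at rt should remove the acetal and return salicylaldehyde 2, where the route is rejoined.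

Further compounds
F1 | step 6 | 1-(2-benzyloxy-3,4,5-trimethoxyphenyl)-3-(3-benzyloxy-4,5-dimethoxyphenyl)prop-2-yn-1-ol (racemic) | COc1cc(C(O)C#Cc2cc(OC)c(OC)c(OCc3ccccc3)c2)c(OCc2ccccc2)c(OC)c1OC
F2 | step 6 | 1-(2-benzyloxy-3,4,5-trimethoxyphenyl)-3-(3-benzyloxy-4,5-dimethoxyphenyl)prop-2-yn-1-one | COc1cc(C(=O)C#Cc2cc(OC)c(OC)c(OCc3ccccc3)c2)c(OCc2ccccc2)c(OC)c1OC
F3 | step 6 | oxime of ynone F2, drawn with the hydroxyl syn to the alkyne | COc1cc(/C(C#Cc2cc(OC)c(OC)c(OCc3ccccc3)c2)=N/O)c(OCc2ccccc2)c(OC)c1OC
F4 | step 7 | 3-(2-hydroxy-3,4,5-trimethoxyphenyl)-5-(3-hydroxy-4,5-dimethoxyphenyl)isoxazole | COc1cc(-c2cc(-c3cc(O)c(OC)c(OC)c3)on2)c(O)c(OC)c1OC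
F5 | step 1 | 1,2,3-trimethoxy-4-(methoxymethoxy)benzene | COCOc1ccc(OC)c(OC)c1OC
F6 | step 1 | 3,4,5-trimethoxy-2-(methoxymethoxy)benzaldehyde | COCOc1c(C=O)cc(OC)c(OC)c1OC
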